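## Analysis of the target

The target 10 is 3,6-dibromo-2-(2,4-dibromophenoxy)phenol, two benzene rings joined by one ether oxygen; ring A carries the hydroxyl at C1, the ether oxygen at C2 and bromines at C3 and C6, and ring B carries bromines at C2' and C4'. There is no stereocenter and no configurationally stable axis, so the problem is purely one of regiochemistry. The sensitive groups are the four aryl C-Br bonds, which make late organometallic or reductive steps unattractive, and the free phenol, which is acidic and strongly activating toward electrophiles. The hard part is ring A: C6, C1, C2 and C3 are contiguous, each bromine is ortho to one oxygen and meta to the other, and C4 and C5, the positions para to the oxygens, are free. Direct halogenation of a catechol mono-ether would go to C4 and C5, so the bromines of ring A must come from a building block that already holds them, whereas in ring B C2' and C4' are ortho and para to O1', exactly where an aryl ether is attacked by electrophiles. The strategy rests on this difference: ring A is bought with its bromines, ring B enters as a bare phenyl group and is brominated last, once ring A is electronically and conformationally shut off. The ring A core is a 3,6-dibromocatechol with equivalent oxygens, so an aryl shift between them under base would regenerate the same compound.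

## Retrosynthetic reasoning

**10 back to 9.** The O-S bond of a methanesulfonate is cut first. A free hydroxyl at C1 would direct an electrophile to C4 of ring A, so in the halogenation step it must be an electron-withdrawing ester. The ester has to survive acid and a Lewis acid, and come off with alkali without touching the four C-Br bonds.

**9 back to 7.** The C4'-Br and C2'-Br bonds are cut, with the 4'-monobromide 8 as the in-flask intermediate. These are the only two bromines at positions that electrophilic substitution chooses by itself. The bromines at C3 and C6 cannot be cut the same way. The cut turns ring B into a plain phenyl group, so the ether can be made from 2. The forward step must brominate ring B and not C4 or C5 of ring A, and must stop after two bromines.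

**7 back to 5 and 6.** The same O-S bond is traced to the sulfonyl chloride 6 and the free phenol 5. This is a routine sulfonylation, placed directly before the key step.

**5 back to 3.** The C1-O bond is traced to a C1-formyl bond, through the formate 4. The formyl group is the activator that allows the ether bond at C2 to be made, and it is then exchanged for oxygen by aryl migration. This avoids mono-arylating a symmetric catechol. The oxidation is placed before the bromination of ring B for two reasons. The unbrominated phenoxy oxygen is the better donor, so ring A migrates more readily. The formyl C-H is also never exposed to the halogenating conditions.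

**3 back to 1 and 2.** The C2-O ether bond is cut. In 1 the fluorine at C2 is ortho to the formyl group, so phenol 2 can displace it by addition-elimination. Both bromines of ring A arrive in 1 in their final positions. The forward step must take the fluorine and leave the C6 bromine, which is also ortho to the formyl group.

## Alternatives that were turned down

**Alternative 1:** Ring A is cut at C1-C6 and C2-C3 into a four-carbon diene holding both bromines and a two-carbon dienophile holding both oxygens. In the forward step 2,5-dibromothiophene 1,1-dioxide A2 and the bis(trimethylsilyl) ketene acetal of (2,4-dibromophenoxy)acetic acid A3 undergo [4+2] cycloaddition. Extrusion of the sulfonyl bridge and elimination of one silyloxy group then give the silyl ether A1, and desilylation of A1 gives 10.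
- For: all four substituents of ring A are placed by construction, the symmetric diene A2 leaves no regiochemical question, and ring B arrives already brominated. On these points it is stronger than the chosen route, and the step count is comparable.
- Against: A2 is an electron-poor diene obtained by a difficult oxidation and is prone to self-addition. A3 is moisture-sensitive and has to be made with strong base next to an aryl bromide ortho to oxygen. Both new bonds form at bromine-bearing diene termini, one of them to the fully substituted acetal carbon, so the cycloaddition is congested.
- Comparison: the chosen route offers standard reactions on stable intermediates from catalogue chemicals, with the one open question being a selectivity that can be followed and tuned.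

**Alternative 2:** The C2-O ether bond and a C1-B bond (the latent C1-O bond) are cut together across an aryne. In the forward step the symmetric aryne released by fluoride from 3,6-dibromo-2-(trimethylsilyl)phenyl trifluoromethanesulfonate A5 inserts into the O-B bond of 2-(2,4-dibromophenoxy)-4,4,5,5-tetramethyl-1,3,2-dioxaborolane A6. This gives the boronate A4, and oxidation of the C-B bond of A4 gives 10.
- For: it is the most convergent plan. The symmetric aryne has no regiochemical issue, and the ether and the latent hydroxyl are set in one step. If it worked it would be shorter than the chosen route.
- Against: A5 must first be built on a ring with two bromines. Fluoride also attacks the boron of A6, which would release free aryloxide and lead to simple protonation. The aryl anion formed after the O-C2 bond is made sits at C1 next to the C6 bromine and can expel bromide before boron is transferred. Insertion into an aryloxy-boron bond is thinly supported.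
- Comparison: the chosen route gives up convergency for reliability and never generates a carbanion ortho to bromine.

**Alternative 3:** Ring B is cut at C1'-C2' and C5'-C6' into a pyrone diene holding both bromines and a vinyl ether attached to ring A. In the forward step 3,5-dibromo-2H-pyran-2-one A8 and the 2-bromovinyl ether A9 undergo [4+2] cycloaddition. Decarboxylation and dehydrobromination of the adduct give the methyl ether A7, and O-demethylation of A7 gives 10.
- For: the polarity is matched, since the oxygen-bearing carbon of the enol ether A9 bonds to C3 of the pyrone A8. The reaction class is well established. The ring B bromines are fixed by A8, so there is no over-bromination question; on that point it is as strong as or stronger than the chosen route.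
- Against: it builds from scratch the one ring whose pattern electrophilic substitution provides directly. A9 needs the fully elaborated ring A phenol with differentiated oxygens, which meets the same ring A problem, plus a bromovinylation. The bromine on the dienophile A9 lowers its reactivity toward A8. After loss of carbon dioxide the adduct can aromatize by expelling the ring A aryloxide instead of bromide, which would destroy the ether bond. A demethylation is added at the end, so the sequence is clearly longer.
- Comparison: the chosen route reaches the same ring B pattern in one flask from far simpler materials.

Key step: step 4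

## Route

Assumption: 1 is taken as a catalogue compound; 10 has no stereocenter, so no stereodescriptor is needed in any name or SMILES.

Step 1
Reactants: 1 3,6-dibromo-2-fluorobenzaldehyde; 2 phenol
Product: 3 3,6-dibromo-2-phenoxybenzaldehyde
Conditions: K2CO3, DMF, 80 °C
Reagents that add atoms: none
Why: Nucleophilic aromatic substitution by addition-elimination: the ortho formyl group stabilizes the Meisenheimer adduct at C2. Fluoride should leave far faster than the C6 bromide because the addition is rate-determining and favours the most electronegative halogen.

Step 2
Reactants: 3 3,6-dibromo-2-phenoxybenzaldehyde
Product: 5 3,6-dibromo-2-phenoxyphenol, via aryl formate 4 (not isolated)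
Conditions: mCPBA, CH2Cl2, rt; then MeOH, HCl (cat.), rt
Reagents that add atoms: mCPBA (3-chloroperoxybenzoic acid), O=C(OO)c1cccc(Cl)c1
Why: Baeyer-Villiger oxidation of an aryl aldehyde (Dakin-type): in the Criegee adduct ring A should migrate to oxygen because its ortho aryloxy group stabilizes the developing positive charge, giving formate 4. Acid-catalysed methanolysis then passes the formyl group to methanol; the aryl bromides and the diaryl ether are inert to both reagents.

Step 3
Reactants: 5 3,6-dibromo-2-phenoxyphenol; 6 methanesulfonyl chloride
Product: 7 3,6-dibromo-2-phenoxyphenyl methanesulfonate
Conditions: Et3N, CH2Cl2, 0 °C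
Reagents that add atoms: none
Why: O-Sulfonylation of a phenol: with Et3N the sulfonyl chloride reacts through the small sulfene, which the hindered 2,6-disubstituted phenoxide should still capture. No other nucleophilic site is present.

Step 4
Reactants: 7 3,6-dibromo-2-phenoxyphenyl methanesulfonate
Product: 9 3,6-dibromo-2-(2,4-dibromophenoxy)phenyl methanesulfonate, via 4'-bromo ether 8 (not isolated)
Conditions: Br2 (2.05 equiv), FeBr3 (cat.), CH2Cl2, 0 °C to rt
Reagents that add atoms: bromine, BrBr
Why: Electrophilic aromatic substitution (Lewis-acid-assisted bromination of an aryl ether): FeBr3 polarizes Br2, ring B attacks through C4', the arenium ion is stabilized by the lone pair of the ether oxygen, and loss of a proton gives 8. The second equivalent enters ortho to oxygen at C2', which is equivalent to C6' in 8, by the same mechanism and gives 9. The closest known reaction is the stepwise bromination of diphenyl ether and of 4-bromophenyl ethers, which goes para first and ortho second. No ring is closed and no stereocenter is formed. Ring selectivity is needed: ring A has only C4 and C5 free and carries two bromines and a sulfonate ester that withdraw electron density. Its two ortho substituents at C1 and C3 should also turn it out of the C-O-C plane, so the oxygen lone pair conjugates with ring B and not with C5. The count should hold at two through the stoichiometry and because a third bromine would have to enter a ring that already carries two. The methanesulfonate is inert to Br2, FeBr3 and the HBr formed, and it keeps the hydroxyl from directing bromine to C4.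

Step 5
Reactants: 9 3,6-dibromo-2-(2,4-dibromophenoxy)phenyl methanesulfonate
Product: 10 3,6-dibromo-2-(2,4-dibromophenoxy)phenol
Conditions: KOH, MeOH/H2O, 65 °C; then aq. HCl
Reagents that add atoms: none
Why: Alkaline hydrolysis of an aryl sulfonate: hydroxide attacks sulfur (or removes a methyl proton to form sulfene) and expels the phenoxide, a good leaving group because of its ortho bromine. The unactivated aryl bromides should not undergo substitution, and an aryl shift between the two catechol oxygens would be degenerate.

## Compound list

1 | 3,6-dibromo-2-fluorobenzaldehyde | O=Cc1c(F)c(Br)ccc1Br | starting material
2 | phenol | Oc1ccccc1 | starting material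
3 | 3,6-dibromo-2-phenoxybenzaldehyde | O=Cc1c(Oc2ccccc2)c(Br)ccc1Br | intermediate
4 | 3,6-dibromo-2-phenoxyphenyl formate | O=COc1c(Oc2ccccc2)c(Br)ccc1Br | intermediate
5 | 3,6-dibromo-2-phenoxyphenol | Oc1c(Oc2ccccc2)c(Br)ccc1Br | intermediate
6 | methanesulfonyl chloride | CS(=O)(=O)Cl | starting material
7 | 3,6-dibromo-2-phenoxyphenyl methanesulfonate | CS(=O)(=O)Oc1c(Br)ccc(Br)c1Oc1ccccc1 | intermediate
8 | 3,6-dibromo-2-(4-bromophenoxy)phenyl methanesulfonate | CS(=O)(=O)Oc1c(Br)ccc(Br)c1Oc1ccc(Br)cc1 | intermediate
9 | 3,6-dibromo-2-(2,4-dibromophenoxy)phenyl methanesulfonate | CS(=O)(=O)Oc1c(Br)ccc(Br)c1Oc1ccc(Br)cc1Br | intermediate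
10 | 3,6-dibromo-2-(2,4-dibromophenoxy)phenol | Oc1c(Br)ccc(Br)c1Oc1ccc(Br)cc1Br | target

## Step count and least certain steps

Total step count: 5. Longest linear sequence: 5 steps (1 to 3 to 5 to 7 to 9 to 10). Steps 3 and 5 are routine; the three steps below carry the risk.

**Step 4 (key step).** The most likely failure is poor control of the degree of bromination. The second, ortho bromination is much slower than the first, so pushing it to completion may start a third substitution at C6', or some attack at C5 of ring A. The result would be a set of closely related bromo homologues that are hard to separate. The fallback gives up the late halogenation and brings the ring B bromines in with the phenol. It sets out from 1: substitution of the fluorine by commercial 2,4-dibromophenol (K2CO3, DMF, 100 °C) gives 3,6-dibromo-2-(2,4-dibromophenoxy)benzaldehyde F1. Baeyer-Villiger oxidation with mCPBA in CH2Cl2 gives 3,6-dibromo-2-(2,4-dibromophenoxy)phenyl formate F2, and acid-catalysed methanolysis of F2 comes back to the route at 10. Both reactions are the known types used in steps 1 and 2.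

**Step 2.** In the Criegee adduct hydride may migrate in place of ring A, which would oxidize the aldehyde to the carboxylic acid level, because ring A carries two bromines. Alternatively, addition of the peracid to the doubly ortho-substituted aldehyde may be slow. The fallback removes the hydride from the migrating centre and sets out from 3. Addition of MeMgBr (THF, -78 °C) gives racemic 1-(3,6-dibromo-2-phenoxyphenyl)ethan-1-ol F3. Oxidation with Dess-Martin periodinane gives 1-(3,6-dibromo-2-phenoxyphenyl)ethan-1-one F4. Baeyer-Villiger oxidation with CF3CO3H (from (CF3CO)2O and H2O2·urea, Na2HPO4, CH2Cl2) can now only move the aryl or the methyl group and should give 3,6-dibromo-2-phenoxyphenyl acetate F5. Methanolysis (K2CO3, MeOH) comes back to the route at 5.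

**Step 1.** The fluorine is flanked by the formyl group and a bromine. At the temperature needed, displacement of the C6 bromide, a second substitution, or base-induced degradation of the aldehyde may compete. The fallback makes the ether bond first and the formyl group afterwards, and sets out from 2. Ullmann coupling with commercial 1,4-dibromo-2-iodobenzene (CuI, N,N-dimethylglycine, Cs2CO3, dioxane, 90 °C), selective for the C-I bond, gives 1,4-dibromo-2-phenoxybenzene F6. Deprotonation with LiN(iPr)2 (THF, -78 °C) at the position between the oxygen and a bromine gives (3,6-dibromo-2-phenoxyphenyl)lithium F7. Trapping F7 with DMF and work-up with aq. HCl comes back to the route at 3.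

## Further compounds

F1 | step 4 | 3,6-dibromo-2-(2,4-dibromophenoxy)benzaldehyde | O=Cc1c(Br)ccc(Br)c1Oc1ccc(Br)cc1Br
F2 | step 4 | 3,6-dibromo-2-(2,4-dibromophenoxy)phenyl formate | O=COc1c(Br)ccc(Br)c1Oc1ccc(Br)cc1Br
F3 | step 2 | racemic 1-(3,6-dibromo-2-phenoxyphenyl)ethan-1-ol | CC(O)c1c(Br)ccc(Br)c1Oc1ccccc1
F4 | step 2 | 1-(3,6-dibromo-2-phenoxyphenyl)ethan-1-one | CC(=O)c1c(Br)ccc(Br)c1Oc1ccccc1
F5 | step 2 | 3,6-dibromo-2-phenoxyphenyl acetate | CC(=O)Oc1c(Br)ccc(Br)c1Oc1ccccc1
F6 | step 1 | 1,4-dibromo-2-phenoxybenzene | Brc1ccc(Br)c(Oc2ccccc2)c1
F7 | step 1 | (3,6-dibromo-2-phenoxyphenyl)lithium | [Li]c1c(Br)ccc(Br)c1Oc1ccccc1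
A1 | alternative 1 | [3,6-dibromo-2-(2,4-dibromophenoxy)phenoxy]trimethylsilane | C[Si](C)(C)Oc1c(Br)ccc(Br)c1Oc1ccc(Br)cc1Br
A2 | alternative 1 | 2,5-dibromothiophene 1,1-dioxide | O=S1(=O)C(Br)=CC=C1Br
A3 | alternative 1 | bis(trimethylsilyl) ketene acetal of (2,4-dibromophenoxy)acetic acid | C[Si](C)(C)OC(O[Si](C)(C)C)=COc1ccc(Br)cc1Br
A4 | alternative 2 | 2-[3,6-dibromo-2-(2,4-dibromophenoxy)phenyl]-4,4,5,5-tetramethyl-1,3,2-dioxaborolane | CC1(C)OB(c2c(Br)ccc(Br)c2Oc2ccc(Br)cc2Br)OC1(C)C
A5 | alternative 2 | 3,6-dibromo-2-(trimethylsilyl)phenyl trifluoromethanesulfonate | C[Si](C)(C)c1c(Br)ccc(Br)c1OS(=O)(=O)C(F)(F)F
A6 | alternative 2 | 2-(2,4-dibromophenoxy)-4,4,5,5-tetramethyl-1,3,2-dioxaborolane | CC1(C)OB(Oc2ccc(Br)cc2Br)OC1(C)C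
A7 | alternative 3 | 1,4-dibromo-2-(2,4-dibromophenoxy)-3-methoxybenzene | COc1c(Br)ccc(Br)c1Oc1ccc(Br)cc1Br
A8 | alternative 3 | 3,5-dibromo-2H-pyran-2-one | O=c1occ(Br)cc1Br
A9 | alternative 3 | 1,4-dibromo-2-[(2-bromoethenyl)oxy]-3-methoxybenzene (either alkene geometry) | COc1c(Br)ccc(Br)c1OC=CBr
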